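A flask that spends one nucleophile per electrophile cannot slow the way the spring run slows.

| setting | spring | dusk | zeta | delta |
|---|---|---|---|---|
| electrophile | 10 mM | 10 mM | 10 mM | 10 mM |
| nucleophile | 16 mM | 19 mM | 20.0 mM | 30.0 mM |
| solid base | 8 mM | 8 mM | 8.00 mM | 8.00 mM |
| remark | run made earlier | run made earlier |  |  |
| time |  |  | 2.0 h | 2.0 h |

| run | time / min | electrophile / % | target / % |
|---|---|---|---|
| spring | 5.00 | 91.8 | 6.2 |
| spring | 8.00 | 86.6 | 10.7 |
| spring | 12.0 | 82.1 | 14.4 |
| spring | 15.0 | 79.1 | 14.5 |
| spring | 25.0 | 71.8 | 20.6 |
| spring | 40.0 | 60.6 | 23.9 |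
| spring | 60.0 | 51.7 | 27.2 |
| dusk | 8.00 | 84.4 | 12.6 |
| dusk | 15.0 | 77.7 | 17.3 |
| dusk | 25.0 | 65.1 | 24.6 |
| dusk | 30.0 | 61.0 | 26.5 |
| dusk | 40.0 | 54.9 | 28.1 |
| dusk | 50.0 | 46.8 | 30.6 |
| dusk | 60.0 | 45.0 | 31.2 |

(standard deviation of a reading: 1 percentage point)

- solid base is a solid; its amount is given per volume of the solution
- at the start none of the solid base is in solution

- part of the electrophile that has reacted at the end, zeta
- part of the electrophile that has reacted at the end, delta
- what raising the concentration of nucleophile from its lowest to its highest value here does to the part of the electrophile that has reacted (changes below 5 percentage points count as none) (it falls / no change / it rises)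

How fast do the two meet? The early dusk reading gives a rate constant of 1.12 L mol⁻¹ min⁻¹, and the early spring reading gives 1.12 L mol⁻¹ min⁻¹, so the rate follows electrophile times free nucleophile.

How much nucleophile is free late? With 4.38 mM of electrophile gone, the spring decay between 40.0 min and 60.0 min reads as 7.12 mM of free nucleophile, but one for one would leave 11.6 mM. So I defined the cost, the free nucleophile lost per electrophile reacted, and read it as 2.03.

What does that leave? Electrophile is the limiting reagent by charge, but in zeta the cost times its charge about equals the nucleophile. Taking the cost as constant, I set free nucleophile in zeta at about 2.03 times the electrophile, which makes the decay a hyperbola, and I reckoned 73.1% reacted. Delta has 9.74 mM of nucleophile to spare, and I reckoned 89.2%.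

The forecast gave 73% for zeta and 89% for delta, with the trend it rises, reasoning “as if released acid protonates it and the solid base barely helps”.

The flask gives 75.2% for zeta and 89.9% for delta; it rises, by 15 percentage points.

    electrophile + nucleophile → acid set free + target (k = 1.07 L mol⁻¹ min⁻¹)
    solid base ⇌ free base, rate k2*(cs2 - [free base]) while solid is left; crystals form when [free base] > cs2 (solubility = 2.40 mM, k = 0.0135 min⁻¹)
    target ⇌ isomer of the product (K = 1.10, k = 0.0310 min⁻¹)
    acid set free + free base ⇌ salt of the base, settled at all times (K = 856 L mol⁻¹)
    acid set free → by-product carried off (k = 0.0318 min⁻¹)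
    nucleophile + acid set free ⇌ protonated nucleophile, settled at all times (K = 1180 L mol⁻¹)

Zeta at 2.00 h holds 4.89 mM of protonated nucleophile against 0.731 mM of salt of the base. Its cost, counted from the nucleophile left, is 1.65, less than my reading.

A neighbour of zeta shows a change that takes this reckoning wrong: with 40 mM of electrophile on 20.0 mM of nucleophile, my cost allows 24.6% reacted. That neighbour reaches 37.3%, more than my cost allows, with 7.1% of its nucleophile left, at a cost of 1.25.

The readings were generated by integration on assumed constants, noise included.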